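## Retrosynthetic overview

1. Target ⇐ sulfoxide elimination that unveils the 11(13)-methylene, after C9-selective isobutyrylation of a macrocyclic 7,8,9-triol.
2. Ten-membered ring (formed second and last) ⇐ Z-selective intramolecular Wittig olefination of a C1 ylide onto the C10 methyl ketone that carries the C9 oxygen. This replaces the usual NHK or RCM closure and sets the 1(10)Z alkene in the ring-forming step.
3. C8/C9 anti-diol and the C10 ketone ⇐ D-proline-catalysed aldol of hydroxyacetone with a C8 aldehyde on the lactone.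
4. γ-Lactone (formed first) with C6 and C7 ⇐ Sharpless epoxidation of a cross-conjugated trienol, then opening of the vinyl epoxide at C6 by the ester carbonyl with inversion.
5. Trienol ⇐ Stille coupling, trans-hydrostannation, Sonogashira coupling and carboalumination from tert-butyl 2-bromoacrylate, propargyl alcohol and 5-chloropent-1-yne.

Assumption: atoms carry germacrane numbers throughout (ring C1–C10, C14 on C10, C15 on C4, lactone carbons C11–C13 on C7), and the sulfide-bearing compounds 11–22 are mixtures of epimers at C11, a centre erased in step 15.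

## Route

Step 1
Reactants: 1 5-chloropent-1-yne
Product: 3 (E)-5-chloro-1-iodo-2-methylpent-1-ene, via alkenylalane 2 (not isolated)
Conditions: AlMe3 (2 equiv), Cp2ZrCl2 (0.2 equiv), CH2Cl2, 0 °C to rt; then I2, THF, −30 °C
Reagents that add atoms: trimethylaluminium, C[Al](C)C; iodine, [I][I]
Why: Negishi zirconium-catalysed carboalumination adds Me and Al syn across the terminal alkyne (Me to the internal carbon) and iodinolysis of the C–Al bond goes with retention, so the E-trisubstituted iodoalkene (future C4=C5) forms as one isomer and the alkyl chloride is untouched.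

Step 2
Reactants: 3 (E)-5-chloro-1-iodo-2-methylpent-1-ene; 4 prop-2-yn-1-ol
Product: 5 (E)-8-chloro-5-methyloct-4-en-2-yn-1-ol
Conditions: PdCl2(PPh3)2 (3 mol%), CuI (6 mol%), Et3N, THF, rt
Reagents that add atoms: none
Why: Sonogashira coupling forms the C5–C6 bond with retention of the E geometry and tolerates the free hydroxyl and the alkyl chloride.

Step 3
Reactants: 5 (E)-8-chloro-5-methyloct-4-en-2-yn-1-ol
Product: 6 (2Z,4E)-8-chloro-5-methyl-2-(tributylstannyl)octa-2,4-dien-1-ol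
Conditions: Bu3SnH (1.1 equiv), [Cp*RuCl]4 (2.5 mol%), CH2Cl2, rt
Reagents that add atoms: tributyltin hydride, CCCC[SnH](CCCC)CCCC
Why: Hydroxyl-directed ruthenium-catalysed trans-hydrostannation places tin on the alkyne carbon next to the carbinol and adds H and Sn anti, which gives the Z-alkenylstannane and fixes the geometry of the future C6=C7 alkene (C8 trans to C5).

Step 4
Reactants: 6 (2Z,4E)-8-chloro-5-methyl-2-(tributylstannyl)octa-2,4-dien-1-ol; 7 tert-butyl 2-bromoprop-2-enoate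
Product: 8 tert-butyl (3E,5E)-9-chloro-3-(hydroxymethyl)-6-methyl-2-methylidenenona-3,5-dienoate
Conditions: Pd(PPh3)4 (5 mol%), CuI (10 mol%), CsF (2 equiv), DMF, 45 °C
Reagents that add atoms: none
Why: Stille coupling promoted by copper and fluoride transfers the alkenyl group from tin with retention, so C11 ends up cis to C5 in the cross-conjugated trienol ester.

Step 5
Reactants: 8 tert-butyl (3E,5E)-9-chloro-3-(hydroxymethyl)-6-methyl-2-methylidenenona-3,5-dienoate
Product: 9 tert-butyl 2-[(2R,3R)-3-[(E)-5-chloro-2-methylpent-1-en-1-yl]-2-(hydroxymethyl)oxiran-2-yl]prop-2-enoate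
Conditions: Ti(OiPr)4 (0.2 equiv), D-(−)-diethyl tartrate (0.24 equiv), tBuOOH (2 equiv), 4 Å MS, CH2Cl2, −20 °C
Reagents that add atoms: tert-butyl hydroperoxide, CC(C)(C)OO
Why: Sharpless asymmetric epoxidation is directed by the primary allylic hydroxyl, so only the C6=C7 alkene reacts, and D-(−)-tartrate gives the (2R,3R)-epoxy alcohol (mirror image of the 2S,3S outcome of L-(+)-tartrate with E-2,3-disubstituted allylic alcohols), which sets C7 and the C6 centre that is inverted next.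

Step 6
Reactants: 9 tert-butyl 2-[(2R,3R)-3-[(E)-5-chloro-2-methylpent-1-en-1-yl]-2-(hydroxymethyl)oxiran-2-yl]prop-2-enoate
Product: 10 (4R,5S)-5-[(E)-5-chloro-2-methylpent-1-en-1-yl]-4-hydroxy-4-(hydroxymethyl)-3-methylideneoxolan-2-one
Conditions: CSA (0.2 equiv), CH2Cl2, 0 °C
Reagents that add atoms: none
Why: Acid-promoted lactonisation of a β,γ-epoxy ester (5-endo epoxide opening): the ester carbonyl oxygen attacks the allylically activated C6 anti to the epoxide C–O bond, so C6 is inverted to S, C7 keeps its oxygen as the R tertiary alcohol, and the tert-butyl group leaves as isobutene.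

Step 7
Reactants: 10 (4R,5S)-5-[(E)-5-chloro-2-methylpent-1-en-1-yl]-4-hydroxy-4-(hydroxymethyl)-3-methylideneoxolan-2-one
Product: 11 (4R,5S)-5-[(E)-5-chloro-2-methylpent-1-en-1-yl]-4-hydroxy-4-(hydroxymethyl)-3-[(phenylsulfanyl)methyl]oxolan-2-one (C3 epimers)
Conditions: PhSH (1.1 equiv), Et3N (0.1 equiv), CH2Cl2, 0 °C
Reagents that add atoms: thiophenol, Sc1ccccc1
Why: Base-catalysed thia-Michael addition masks the α-methylene lactone, which would not survive the amine catalyst and the ylide used later; the new C11 centre forms as an inconsequential epimer mixture.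

Step 8
Reactants: 11 (4R,5S)-5-[(E)-5-chloro-2-methylpent-1-en-1-yl]-4-hydroxy-4-(hydroxymethyl)-3-[(phenylsulfanyl)methyl]oxolan-2-one (C3 epimers)
Product: 12 (2S,3S)-2-[(E)-5-chloro-2-methylpent-1-en-1-yl]-3-hydroxy-5-oxo-4-[(phenylsulfanyl)methyl]oxolane-3-carbaldehyde (C4 epimers)
Conditions: SO3·pyridine, DMSO, iPr2NEt, CH2Cl2, 0 °C
Reagents that add atoms: none
Why: Parikh–Doering oxidation converts the primary alcohol into the aldehyde without touching the sulfide or the tertiary alcohol, and the aldehyde cannot epimerise because its α-carbon is quaternary.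

Step 9
Reactants: 12 (2S,3S)-2-[(E)-5-chloro-2-methylpent-1-en-1-yl]-3-hydroxy-5-oxo-4-[(phenylsulfanyl)methyl]oxolane-3-carbaldehyde (C4 epimers); 13 1-hydroxypropan-2-one
Product: 14 (4R,5S)-5-[(E)-5-chloro-2-methylpent-1-en-1-yl]-4-[(1S,2R)-1,2-dihydroxy-3-oxobutyl]-4-hydroxy-3-[(phenylsulfanyl)methyl]oxolan-2-one (C3 epimers)
Conditions: D-proline (30 mol%), DMSO, rt, 13 in tenfold excess
Reagents that add atoms: none
Why: Proline-catalysed direct aldol reaction of hydroxyacetone (enamine catalysis, anti-selective): with D-proline the hydroxyl-bearing carbon adds to the activated, non-enolisable α-hydroxy aldehyde through the hydrogen-bonded chair transition state, giving the anti-diol with C8 as S and C9 in the target arrangement (labelled R while C10 is a ketone), the mirror image of the 3S,4S sense of L-proline.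

Step 10
Reactants: 14 (4R,5S)-5-[(E)-5-chloro-2-methylpent-1-en-1-yl]-4-[(1S,2R)-1,2-dihydroxy-3-oxobutyl]-4-hydroxy-3-[(phenylsulfanyl)methyl]oxolan-2-one (C3 epimers)
Product: 15 (4S,5S)-5-[(E)-5-chloro-2-methylpent-1-en-1-yl]-4-[(1S,2R)-3-oxo-1,2-bis(triethylsilyloxy)butyl]-3-[(phenylsulfanyl)methyl]-4-(triethylsilyloxy)oxolan-2-one (C3 epimers)
Conditions: Et3SiOTf (4.5 equiv), 2,6-lutidine, CH2Cl2, −78 to 0 °C
Reagents that add atoms: triethylsilyl trifluoromethanesulfonate, CC[Si](CC)(CC)OS(=O)(=O)C(F)(F)F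
Why: Silylation with the silyl triflate and a hindered pyridine base caps all three hydroxyls, including the tertiary one, without enolising the ketone, which blocks retro-aldol cleavage and alkoxide formation in the olefination (the descriptor change at the ring carbon is only a priority change).

Step 11
Reactants: 15 (4S,5S)-5-[(E)-5-chloro-2-methylpent-1-en-1-yl]-4-[(1S,2R)-3-oxo-1,2-bis(triethylsilyloxy)butyl]-3-[(phenylsulfanyl)methyl]-4-(triethylsilyloxy)oxolan-2-one (C3 epimers)
Product: 17 [(4E)-4-methyl-5-{(2S,3S)-5-oxo-3-[(1S,2R)-3-oxo-1,2-bis(triethylsilyloxy)butyl]-4-[(phenylsulfanyl)methyl]-3-(triethylsilyloxy)oxolan-2-yl}pent-4-en-1-yl]triphenylphosphonium iodide, via iodide 16 (not isolated)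
Conditions: NaI (3 equiv), PPh3 (2 equiv), NaHCO3, MeCN, 80 °C
Reagents that add atoms: sodium iodide, [Na+].[I-]; triphenylphosphine, c1ccc(cc1)P(c1ccccc1)c1ccccc1
Why: Finkelstein exchange in situ gives the primary iodide, which alkylates triphenylphosphine (SN2) to the phosphonium salt under neutral conditions that leave the silyl ethers, ketone, lactone and sulfide intact.

Step 12
Reactants: 17 [(4E)-4-methyl-5-{(2S,3S)-5-oxo-3-[(1S,2R)-3-oxo-1,2-bis(triethylsilyloxy)butyl]-4-[(phenylsulfanyl)methyl]-3-(triethylsilyloxy)oxolan-2-yl}pent-4-en-1-yl]triphenylphosphonium iodide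
Product: 19 (6S,7S,8S,9S)-13-(phenylsulfanyl)-7,8,9-tris(triethylsilyloxy)germacra-1(10)Z,4E-dien-12,6-olide (C11 epimers), via ylide 18 (not isolated)
Conditions: KN(SiMe3)2 (1.05 equiv) added to 17 in THF (0.002 M), −78 °C to 40 °C
Reagents that add atoms: none
Why: Proposed new method: deprotonation gives the non-stabilised C1 ylide, which adds to the C10 methyl ketone through the kinetically preferred oxaphosphetane that places the silyloxy-bearing C9 and the ylide chain (C2) cis, so cycloreversion closes the ten-membered ring and sets the 1(10)Z alkene in one Wittig step; the closest known reactions are the intermolecular Z-selective Wittig olefination of α-alkoxy ketones with non-stabilised ylides and Wittig cyclisations of ω-oxoalkylphosphonium salts, and the medium-ring closure is helped by the rigid lactone, the E-alkene in the tether, the cis preference of the ring and high dilution.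

Step 13
Reactants: 19 (6S,7S,8S,9S)-13-(phenylsulfanyl)-7,8,9-tris(triethylsilyloxy)germacra-1(10)Z,4E-dien-12,6-olide (C11 epimers)
Product: 20 (6S,7R,8S,9S)-7,8,9-trihydroxy-13-(phenylsulfanyl)germacra-1(10)Z,4E-dien-12,6-olide (C11 epimers)
Conditions: HF·pyridine, pyridine, THF, 0 °C to rt
Reagents that add atoms: none
Why: Fluoride-mediated desilylation removes the three triethylsilyl ethers under buffered conditions that do not affect the lactone, the sulfide or the alkenes.

Step 14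
Reactants: 20 (6S,7R,8S,9S)-7,8,9-trihydroxy-13-(phenylsulfanyl)germacra-1(10)Z,4E-dien-12,6-olide (C11 epimers)
Product: 21 (6S,7R,8S,9S)-7,8-dihydroxy-9-(2-methylpropanoyloxy)-13-(phenylsulfanyl)germacra-1(10)Z,4E-dien-12,6-olide (C11 epimers)
Conditions: (iPrCO)2O (1.2 equiv), DMAP (0.1 equiv), Et3N, CH2Cl2, −40 °C
Reagents that add atoms: isobutyric anhydride, CC(C)C(=O)OC(=O)C(C)C
Why: Kinetically controlled DMAP-catalysed acylation esterifies the allylic C9 hydroxyl, the least hindered of the three, while the C8 hydroxyl next to the quaternary C7 and the tertiary C7 hydroxyl stay free at low temperature.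

Step 15
Reactants: 21 (6S,7R,8S,9S)-7,8-dihydroxy-9-(2-methylpropanoyloxy)-13-(phenylsulfanyl)germacra-1(10)Z,4E-dien-12,6-olide (C11 epimers)
Product: 23 (6S,7R,8S,9S)-7,8-dihydroxy-9-(2-methylpropanoyloxy)germacra-1(10)Z,4E,11(13)-trien-12,6-olide, via sulfoxide 22 (not isolated)
Conditions: mCPBA (1.05 equiv), CH2Cl2, −78 °C; then toluene, NaHCO3, 100 °C
Reagents that add atoms: none
Why: Sulfide oxidation followed by thermal syn-elimination of the β-sulfinyl lactone (sulfoxide pyrolysis) regenerates the α-methylene lactone; mCPBA at −78 °C oxidises sulfur much faster than the trisubstituted alkenes, and no stereocentre is touched while C11 becomes sp2.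

## Compound list

1 | 5-chloropent-1-yne | C#CCCCCl | starting material
2 | (E)-(5-chloro-2-methylpent-1-en-1-yl)dimethylalane | ClCCC/C(C)=C/[Al](C)C | intermediate
3 | (E)-5-chloro-1-iodo-2-methylpent-1-ene | ClCCC/C(C)=C/I | intermediate
4 | prop-2-yn-1-ol | C#CCO | starting material
5 | (E)-8-chloro-5-methyloct-4-en-2-yn-1-ol | OCC#C/C=C(\C)CCCCl | intermediate
6 | (2Z,4E)-8-chloro-5-methyl-2-(tributylstannyl)octa-2,4-dien-1-ol | OC/C([Sn](CCCC)(CCCC)CCCC)=C/C=C(\C)CCCCl | intermediate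
7 | tert-butyl 2-bromoprop-2-enoate | C=C(Br)C(=O)OC(C)(C)C | starting material
8 | tert-butyl (3E,5E)-9-chloro-3-(hydroxymethyl)-6-methyl-2-methylidenenona-3,5-dienoate | C=C(C(=O)OC(C)(C)C)\C(CO)=C/C=C(\C)CCCCl | intermediate
9 | tert-butyl 2-[(2R,3R)-3-[(E)-5-chloro-2-methylpent-1-en-1-yl]-2-(hydroxymethyl)oxiran-2-yl]prop-2-enoate | C=C(C(=O)OC(C)(C)C)[C@]1(CO)O[C@@H]1/C=C(\C)CCCCl | intermediate
10 | (4R,5S)-5-[(E)-5-chloro-2-methylpent-1-en-1-yl]-4-hydroxy-4-(hydroxymethyl)-3-methylideneoxolan-2-one | C=C1C(=O)O[C@@H](/C=C(\C)CCCCl)[C@]1(O)CO | intermediate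
11 | (4R,5S)-5-[(E)-5-chloro-2-methylpent-1-en-1-yl]-4-hydroxy-4-(hydroxymethyl)-3-[(phenylsulfanyl)methyl]oxolan-2-one (C3 epimers) | c1ccccc1SCC1C(=O)O[C@@H](/C=C(\C)CCCCl)[C@]1(O)CO | intermediate
12 | (2S,3S)-2-[(E)-5-chloro-2-methylpent-1-en-1-yl]-3-hydroxy-5-oxo-4-[(phenylsulfanyl)methyl]oxolane-3-carbaldehyde (C4 epimers) | c1ccccc1SCC1C(=O)O[C@@H](/C=C(\C)CCCCl)[C@]1(O)C=O | intermediate
13 | 1-hydroxypropan-2-one (hydroxyacetone) | CC(=O)CO | starting material
14 | (4R,5S)-5-[(E)-5-chloro-2-methylpent-1-en-1-yl]-4-[(1S,2R)-1,2-dihydroxy-3-oxobutyl]-4-hydroxy-3-[(phenylsulfanyl)methyl]oxolan-2-one (C3 epimers) | c1ccccc1SCC1C(=O)O[C@@H](/C=C(\C)CCCCl)[C@]1(O)[C@@H](O)[C@@H](O)C(C)=O | intermediate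
15 | (4S,5S)-5-[(E)-5-chloro-2-methylpent-1-en-1-yl]-4-[(1S,2R)-3-oxo-1,2-bis(triethylsilyloxy)butyl]-3-[(phenylsulfanyl)methyl]-4-(triethylsilyloxy)oxolan-2-one (C3 epimers) | c1ccccc1SCC1C(=O)O[C@@H](/C=C(\C)CCCCl)[C@]1(O[Si](CC)(CC)CC)[C@@H](O[Si](CC)(CC)CC)[C@@H](O[Si](CC)(CC)CC)C(C)=O | intermediate
16 | (4S,5S)-5-[(E)-5-iodo-2-methylpent-1-en-1-yl]-4-[(1S,2R)-3-oxo-1,2-bis(triethylsilyloxy)butyl]-3-[(phenylsulfanyl)methyl]-4-(triethylsilyloxy)oxolan-2-one (C3 epimers) | c1ccccc1SCC1C(=O)O[C@@H](/C=C(\C)CCCI)[C@]1(O[Si](CC)(CC)CC)[C@@H](O[Si](CC)(CC)CC)[C@@H](O[Si](CC)(CC)CC)C(C)=O | intermediate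
17 | [(4E)-4-methyl-5-{(2S,3S)-5-oxo-3-[(1S,2R)-3-oxo-1,2-bis(triethylsilyloxy)butyl]-4-[(phenylsulfanyl)methyl]-3-(triethylsilyloxy)oxolan-2-yl}pent-4-en-1-yl]triphenylphosphonium iodide | c1ccccc1SCC1C(=O)O[C@@H](/C=C(\C)CCC[P+](c2ccccc2)(c2ccccc2)c2ccccc2)[C@]1(O[Si](CC)(CC)CC)[C@@H](O[Si](CC)(CC)CC)[C@@H](O[Si](CC)(CC)CC)C(C)=O.[I-] | intermediate
18 | [(4E)-4-methyl-5-{(2S,3S)-5-oxo-3-[(1S,2R)-3-oxo-1,2-bis(triethylsilyloxy)butyl]-4-[(phenylsulfanyl)methyl]-3-(triethylsilyloxy)oxolan-2-yl}pent-4-en-1-ylidene]triphenylphosphorane | c1ccccc1SCC1C(=O)O[C@@H](/C=C(\C)CCC=P(c2ccccc2)(c2ccccc2)c2ccccc2)[C@]1(O[Si](CC)(CC)CC)[C@@H](O[Si](CC)(CC)CC)[C@@H](O[Si](CC)(CC)CC)C(C)=O | intermediate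
19 | (6S,7S,8S,9S)-13-(phenylsulfanyl)-7,8,9-tris(triethylsilyloxy)germacra-1(10)Z,4E-dien-12,6-olide (C11 epimers) | c1ccccc1SCC1C(=O)O[C@H]2/C=C(\C)CC/C=C(/C)[C@H](O[Si](CC)(CC)CC)[C@H](O[Si](CC)(CC)CC)[C@]12O[Si](CC)(CC)CC | intermediate
20 | (6S,7R,8S,9S)-7,8,9-trihydroxy-13-(phenylsulfanyl)germacra-1(10)Z,4E-dien-12,6-olide (C11 epimers) | c1ccccc1SCC1C(=O)O[C@H]2/C=C(\C)CC/C=C(/C)[C@H](O)[C@H](O)[C@]12O | intermediate
21 | (6S,7R,8S,9S)-7,8-dihydroxy-9-(2-methylpropanoyloxy)-13-(phenylsulfanyl)germacra-1(10)Z,4E-dien-12,6-olide (C11 epimers) | c1ccccc1SCC1C(=O)O[C@H]2/C=C(\C)CC/C=C(/C)[C@H](OC(=O)C(C)C)[C@H](O)[C@]12O | intermediate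
22 | (6S,7R,8S,9S)-7,8-dihydroxy-9-(2-methylpropanoyloxy)-13-(phenylsulfinyl)germacra-1(10)Z,4E-dien-12,6-olide (C11 and sulfur epimers) | O=S(c1ccccc1)CC1C(=O)O[C@H]2/C=C(\C)CC/C=C(/C)[C@H](OC(=O)C(C)C)[C@H](O)[C@]12O | intermediate
23 | (6S,7R,8S,9S)-7,8-dihydroxy-9-(2-methylpropanoyloxy)germacra-1(10)Z,4E,11(13)-trien-12,6-olide (CNP0301808.4) | C=C1C(=O)O[C@H]2/C=C(\C)CC/C=C(/C)[C@H](OC(=O)C(C)C)[C@H](O)[C@]12O | target

## Step count and weak points

Total step count: 15. Longest linear sequence: 15 steps (1 to 23); 4, 7 and 13 enter as purchased building blocks.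

Most likely to fail:

Step 12 (Wittig closure of the ten-membered ring). Medium-ring closure by a non-stabilised ylide is not established, and enolisation of the ketone or oligomerisation may win. The fallback sets out from 15 and comes back at 19 by forming the same C1=C10 bond through ring-closing metathesis. NaI in acetone gives the iodide 16, now isolated. Anhydrous trimethylamine N-oxide in DMSO oxidises it to the keto-aldehyde (4S,5S)-5-[(E)-2-methyl-5-oxopent-1-en-1-yl]-4-[(1S,2R)-3-oxo-1,2-bis(triethylsilyloxy)butyl]-3-[(phenylsulfanyl)methyl]-4-(triethylsilyloxy)oxolan-2-one F1. Excess Ph3P=CH2 (from Ph3PCH3Br and KN(SiMe3)2) methylenates both carbonyl groups to the diene (4S,5S)-5-[(E)-2-methylhexa-1,5-dien-1-yl]-4-[(1S,2S)-3-methyl-1,2-bis(triethylsilyloxy)but-3-en-1-yl]-3-[(phenylsulfanyl)methyl]-4-(triethylsilyloxy)oxolan-2-one F2. The second-generation Grubbs catalyst RuCl2(=CHPh)(PCy3)(H2IMes) in dilute toluene at 80 °C then closes the ring to 19; here the Z geometry rests on the cis preference of the cyclodecadiene rather than on the α-alkoxy effect, and the aryl sulfide may slow the catalyst.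

Step 9 (proline aldol). The aldehyde is α-quaternary, and the catalyst must override any substrate bias, so rate and diastereoselectivity are uncertain.

Step 14 (C9-selective acylation of the triol). The C8 hydroxyl may compete, or the acyl group may migrate. The fallback sets out from 19 and comes back at 21 by differentiating the hydroxyls through their silyl ethers. PPTS in MeOH/CH2Cl2 at −10 °C cleaves only the least hindered, allylic C9 silyl ether, giving (6S,7S,8S,9S)-9-hydroxy-13-(phenylsulfanyl)-7,8-bis(triethylsilyloxy)germacra-1(10)Z,4E-dien-12,6-olide F3. Isobutyric anhydride with DMAP acylates its single free hydroxyl to (6S,7S,8S,9S)-9-(2-methylpropanoyloxy)-13-(phenylsulfanyl)-7,8-bis(triethylsilyloxy)germacra-1(10)Z,4E-dien-12,6-olide F4. HF·pyridine then removes the two remaining silyl groups to give 21.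

## Further compounds

F1 | step 12 | (4S,5S)-5-[(E)-2-methyl-5-oxopent-1-en-1-yl]-4-[(1S,2R)-3-oxo-1,2-bis(triethylsilyloxy)butyl]-3-[(phenylsulfanyl)methyl]-4-(triethylsilyloxy)oxolan-2-one (C3 epimers) | c1ccccc1SCC1C(=O)O[C@@H](/C=C(\C)CCC=O)[C@]1(O[Si](CC)(CC)CC)[C@@H](O[Si](CC)(CC)CC)[C@@H](O[Si](CC)(CC)CC)C(C)=O
F2 | step 12 | (4S,5S)-5-[(E)-2-methylhexa-1,5-dien-1-yl]-4-[(1S,2S)-3-methyl-1,2-bis(triethylsilyloxy)but-3-en-1-yl]-3-[(phenylsulfanyl)methyl]-4-(triethylsilyloxy)oxolan-2-one (C3 epimers) | c1ccccc1SCC1C(=O)O[C@@H](/C=C(\C)CCC=C)[C@]1(O[Si](CC)(CC)CC)[C@@H](O[Si](CC)(CC)CC)[C@@H](O[Si](CC)(CC)CC)C(C)=C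
F3 | step 14 | (6S,7S,8S,9S)-9-hydroxy-13-(phenylsulfanyl)-7,8-bis(triethylsilyloxy)germacra-1(10)Z,4E-dien-12,6-olide (C11 epimers) | c1ccccc1SCC1C(=O)O[C@H]2/C=C(\C)CC/C=C(/C)[C@H](O)[C@H](O[Si](CC)(CC)CC)[C@]12O[Si](CC)(CC)CC
F4 | step 14 | (6S,7S,8S,9S)-9-(2-methylpropanoyloxy)-13-(phenylsulfanyl)-7,8-bis(triethylsilyloxy)germacra-1(10)Z,4E-dien-12,6-olide (C11 epimers) | c1ccccc1SCC1C(=O)O[C@H]2/C=C(\C)CC/C=C(/C)[C@H](OC(=O)C(C)C)[C@H](O[Si](CC)(CC)CC)[C@]12O[Si](CC)(CC)CC
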